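**Plan**
- Retrosynthesis: the C2–C3 bond of the pyranone ring is cut first (carbenoid C–H insertion), then the diazo group goes back to a methyl ketone, then the aryl O–C(sec-alkyl) bond is cut (Mitsunobu) to a 4-bromo-2,5-dihydroxyacetophenone and (S)-sulcatol; the tertiary alcohol comes from the chain alkene.
- Forward: the arene is built first (Friedel–Crafts acylation, demethylation, 5-O-MOM), the chain is joined at oxygen, hydrated and silylated, the acetyl group is turned into a diazomethyl ketone, and the pyranone ring is closed last, before deprotection.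
- Enabling feature: C2 is bound to the ring oxygen O1, so in the open precursor it is the methine C–H of an aryl sec-alkyl ether. The benzene ring holds it, through C4–C4a–C8a–O1, six atoms from the ketone α-carbon C3, so a carbene at C3 can insert into the C2–H bond.
- Stereochemistry: the only stereocentre comes from (S)-sulcatol. Mitsunobu inversion gives the (R)-ether, and the C–H insertion proceeds with retention, turning it into the quaternary (R)-C2.

Key step: step 8

Assumption: (2S)-6-methylhept-5-en-2-ol ((S)-sulcatol) is taken as a purchasable, enantiopure chiral-pool alcohol.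

**Step 1**
Reactants: 1 2-bromo-1,4-dimethoxybenzene
Product: 2 1-(4-bromo-2,5-dimethoxyphenyl)ethan-1-one
Conditions: AcCl, AlCl3, CH2Cl2, 0 °C → rt
Reagents that add atoms: acetyl chloride CC(=O)Cl
Why: Friedel–Crafts acylation should occur at the methoxy-activated position para to bromine, the least hindered one; any ortho O-demethylation by AlCl3 is harmless because step 2 removes both methyl groups.

**Step 2**
Reactants: 2 1-(4-bromo-2,5-dimethoxyphenyl)ethan-1-one
Product: 3 1-(4-bromo-2,5-dihydroxyphenyl)ethan-1-one
Conditions: BBr3 (3 equiv), CH2Cl2, −78 °C → rt; then H2O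
Reagents that add atoms: none
Why: Lewis-acid cleavage of aryl methyl ethers with BBr3 should free both phenols while the aryl bromide and the ketone stay untouched.

**Step 3**
Reactants: 3 1-(4-bromo-2,5-dihydroxyphenyl)ethan-1-one
Product: 4 1-[4-bromo-2-hydroxy-5-(methoxymethoxy)phenyl]ethan-1-one
Conditions: MOMCl (1.05 equiv), iPr2NEt, CH2Cl2, 0 °C
Reagents that add atoms: chloromethyl methyl ether COCCl
Why: Selective O-alkylation (MOM protection) is expected at the 5-OH, because the 2-OH is locked in a hydrogen bond to the acetyl carbonyl and is much less nucleophilic.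

**Step 4**
Reactants: 4 1-[4-bromo-2-hydroxy-5-(methoxymethoxy)phenyl]ethan-1-one; 5 (2S)-6-methylhept-5-en-2-ol
Product: 6 1-[4-bromo-5-(methoxymethoxy)-2-{[(2R)-6-methylhept-5-en-2-yl]oxy}phenyl]ethan-1-one
Conditions: PPh3, DIAD, THF, 0 °C → rt
Reagents that add atoms: none
Why: Mitsunobu etherification displaces the activated secondary carbinol by the phenol in an SN2 step with inversion, so the (S)-alcohol should give the (R)-aryl ether.

**Step 5**
Reactants: 6 1-[4-bromo-5-(methoxymethoxy)-2-{[(2R)-6-methylhept-5-en-2-yl]oxy}phenyl]ethan-1-one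
Product: 7 1-[4-bromo-2-{[(2R)-6-hydroxy-6-methylheptan-2-yl]oxy}-5-(methoxymethoxy)phenyl]ethan-1-one
Conditions: Co(acac)2 (cat.), PhSiH3, O2 (1 atm), THF/iPrOH, rt; aqueous work-up
Reagents that add atoms: dioxygen O=O
Why: Mukaiyama hydration (cobalt hydrogen-atom transfer, then trapping of the tertiary radical by O2) should give the Markovnikov tertiary alcohol and tolerate the aryl ketone, aryl bromide, acetal and the remote stereocentre.

**Step 6**
Reactants: 7 1-[4-bromo-2-{[(2R)-6-hydroxy-6-methylheptan-2-yl]oxy}-5-(methoxymethoxy)phenyl]ethan-1-one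
Product: 8 1-[4-bromo-5-(methoxymethoxy)-2-({(2R)-6-methyl-6-[(triethylsilyl)oxy]heptan-2-yl}oxy)phenyl]ethan-1-one
Conditions: TESOTf, 2,6-lutidine, CH2Cl2, −78 °C; aq. NaHCO3 work-up
Reagents that add atoms: triethylsilyl trifluoromethanesulfonate CC[Si](CC)(CC)OS(=O)(=O)C(F)(F)F
Why: Silyl triflate silylation is fast on a hindered tertiary alcohol at low temperature and removes the O–H that would be acylated in step 7 and undergo carbenoid O–H insertion in step 8.

**Step 7**
Reactants: 8 1-[4-bromo-5-(methoxymethoxy)-2-({(2R)-6-methyl-6-[(triethylsilyl)oxy]heptan-2-yl}oxy)phenyl]ethan-1-one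
Product: 10 1-[4-bromo-5-(methoxymethoxy)-2-({(2R)-6-methyl-6-[(triethylsilyl)oxy]heptan-2-yl}oxy)phenyl]-2-diazoethan-1-one, via trifluoroacetyl 1,3-diketone 9 (not isolated)
Conditions: LiHMDS, THF, −78 °C; CF3CO2CH2CF3; cold 5% aq. HCl wash; then MsN3, Et3N, H2O, MeCN, rt
Reagents that add atoms: 2,2,2-trifluoroethyl trifluoroacetate O=C(OCC(F)(F)F)C(F)(F)F; methanesulfonyl azide CS(=O)(=O)N=[N+]=[N-]
Why: Detrifluoroacetylative diazo transfer (Danheiser variant of the Regitz reaction): the only enolisable position is C-trifluoroacetylated as a temporary activating group, which is split off again when the sulfonyl azide delivers N2.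

**Step 8**
Reactants: 10 1-[4-bromo-5-(methoxymethoxy)-2-({(2R)-6-methyl-6-[(triethylsilyl)oxy]heptan-2-yl}oxy)phenyl]-2-diazoethan-1-one
Product: 11 (2R)-7-bromo-6-(methoxymethoxy)-2-methyl-2-{4-methyl-4-[(triethylsilyl)oxy]pentyl}-2,3-dihydro-4H-chromen-4-one
Conditions: Rh2(OAc)4 (1 mol%), CH2Cl2, rt, slow addition of 10 at high dilution
Reagents that add atoms: none
Why: Rh2(OAc)4 should decompose the diazo ketone with loss of N2 to an electrophilic rhodium carbenoid at the future C3, which inserts through a concerted three-centre transition state into the methine C–H bond α to the aryl ether oxygen (the future C2) and so forms the C2–C3 bond. The closest known reaction type is the intramolecular Rh(II)-carbenoid C–H insertion of ortho-alkoxyaryl diazo ketones to chroman-4-ones, together with the stereoretentive carbenoid insertion into tertiary C–H bonds. The pyranone ring closes in a six-membered (1,6) insertion mode, the atoms C4, C4a, C8a and O1 between the two reacting centres being held in place by the benzene ring. The new quaternary centre C2 is controlled by the substrate: the C–C bond forms on the face from which hydrogen leaves, so the configuration of the (R)-ether carbon is retained and the descriptor stays (R). The step needs site selectivity for this one C–H bond and chemoselectivity against attack of the carbenoid on the lone pair of O1 (oxonium ylide). The first is secured because this is the only C–H that is both tertiary and oxygen-activated and the only one within reach of a six-membered transition state, with no O–H or alkene left in the substrate; the second rests on the ether oxygen being a poor ylide donor, since its lone pair is delocalised into the ortho-acyl arene and it is shielded by the secondary alkyl group.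

**Step 9**
Reactants: 11 (2R)-7-bromo-6-(methoxymethoxy)-2-methyl-2-{4-methyl-4-[(triethylsilyl)oxy]pentyl}-2,3-dihydro-4H-chromen-4-one
Product: 12 (2R)-7-bromo-6-hydroxy-2-(4-hydroxy-4-methylpentyl)-2-methyl-2,3-dihydro-4H-chromen-4-one
Conditions: 3 M aq. HCl, THF, rt → 40 °C
Reagents that add atoms: none
Why: Acid hydrolysis should cleave the MOM acetal and the TES ether in one operation without ionising the tertiary alcohol, and it avoids base, which could racemise C2 by retro-oxa-Michael opening and re-closure.

**Compound list**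
1 | 2-bromo-1,4-dimethoxybenzene | COc1ccc(OC)c(Br)c1 | starting material
2 | 1-(4-bromo-2,5-dimethoxyphenyl)ethan-1-one | CC(=O)c1cc(OC)c(Br)cc1OC | intermediate
3 | 1-(4-bromo-2,5-dihydroxyphenyl)ethan-1-one | CC(=O)c1cc(O)c(Br)cc1O | intermediate
4 | 1-[4-bromo-2-hydroxy-5-(methoxymethoxy)phenyl]ethan-1-one | CC(=O)c1cc(OCOC)c(Br)cc1O | intermediate
5 | (2S)-6-methylhept-5-en-2-ol ((S)-sulcatol) | CC(C)=CCC[C@H](C)O | starting material
6 | 1-[4-bromo-5-(methoxymethoxy)-2-{[(2R)-6-methylhept-5-en-2-yl]oxy}phenyl]ethan-1-one | CC(C)=CCC[C@@H](C)Oc1cc(Br)c(OCOC)cc1C(C)=O | intermediate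
7 | 1-[4-bromo-2-{[(2R)-6-hydroxy-6-methylheptan-2-yl]oxy}-5-(methoxymethoxy)phenyl]ethan-1-one | CC(C)(O)CCC[C@@H](C)Oc1cc(Br)c(OCOC)cc1C(C)=O | intermediate
8 | 1-[4-bromo-5-(methoxymethoxy)-2-({(2R)-6-methyl-6-[(triethylsilyl)oxy]heptan-2-yl}oxy)phenyl]ethan-1-one | CC[Si](CC)(CC)OC(C)(C)CCC[C@@H](C)Oc1cc(Br)c(OCOC)cc1C(C)=O | intermediate
9 | 1-[4-bromo-5-(methoxymethoxy)-2-({(2R)-6-methyl-6-[(triethylsilyl)oxy]heptan-2-yl}oxy)phenyl]-4,4,4-trifluorobutane-1,3-dione | CC[Si](CC)(CC)OC(C)(C)CCC[C@@H](C)Oc1cc(Br)c(OCOC)cc1C(=O)CC(=O)C(F)(F)F | intermediate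
10 | 1-[4-bromo-5-(methoxymethoxy)-2-({(2R)-6-methyl-6-[(triethylsilyl)oxy]heptan-2-yl}oxy)phenyl]-2-diazoethan-1-one | CC[Si](CC)(CC)OC(C)(C)CCC[C@@H](C)Oc1cc(Br)c(OCOC)cc1C(=O)C=[N+]=[N-] | intermediate
11 | (2R)-7-bromo-6-(methoxymethoxy)-2-methyl-2-{4-methyl-4-[(triethylsilyl)oxy]pentyl}-2,3-dihydro-4H-chromen-4-one | CC[Si](CC)(CC)OC(C)(C)CCC[C@]1(C)CC(=O)c2cc(OCOC)c(Br)cc2O1 | intermediate
12 | (2R)-7-bromo-6-hydroxy-2-(4-hydroxy-4-methylpentyl)-2-methyl-2,3-dihydro-4H-chromen-4-one | CC(C)(O)CCC[C@]1(C)CC(=O)c2cc(O)c(Br)cc2O1 | target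

**Summary**
Total step count: 9. Longest linear sequence: 9 steps (1 → 12).

**Steps most likely to fail**

Step 8. The carbenoid may be captured by the lone pair of the ether oxygen to give a five-membered oxonium ylide, which would then undergo a 1,2-shift or β-elimination with loss of the side chain; a stepwise hydride-transfer pathway could also erode the configuration at C2. Fallback, setting out from 4: a Kabbe condensation with commercial 6-hydroxy-6-methylheptan-2-one (pyrrolidine, MeOH, reflux; enamine aldol, then oxa-Michael closure) should give racemic 7-bromo-2-(4-hydroxy-4-methylpentyl)-6-(methoxymethoxy)-2-methylchroman-4-one F1. Preparative chromatography on a chiral stationary phase should separate the (2R)-enantiomer F2 from the (2S)-enantiomer F3, which is set aside. Treatment of F2 with 3 M aq. HCl in THF removes the MOM group and the route is rejoined at 12.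

Step 4. The hydrogen-bonded, hindered ortho-acyl phenol may couple slowly, so that elimination of the activated alcohol or its capture by the hydrazide competes. Fallback, setting out from 5: MsCl and Et3N in CH2Cl2 at 0 °C should give (2S)-6-methylhept-5-en-2-yl methanesulfonate F4. Alkylation of phenol 4 with F4 (Cs2CO3, DMF, 50 °C) is an SN2 displacement with inversion and comes back to the route at 6.

Step 5. Hydrogen-atom transfer may end in net reduction of the alkene instead of oxygen capture, or the silane may reduce the aryl ketone. Fallback, setting out from 6: oxymercuration (Hg(OAc)2, THF/H2O) should give the acetoxymercurio tertiary alcohol F5. Demercuration with NaBH4/NaOH also reduces the ketone and gives 1-[4-bromo-2-{[(2R)-6-hydroxy-6-methylheptan-2-yl]oxy}-5-(methoxymethoxy)phenyl]ethan-1-ol F6 as a mixture of carbinol epimers. Oxidation of the benzylic alcohol with MnO2 in CH2Cl2 leaves the tertiary alcohol untouched and comes back to the route at 7.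

**Further compounds**
F1 | step 8 | racemic 7-bromo-2-(4-hydroxy-4-methylpentyl)-6-(methoxymethoxy)-2-methylchroman-4-one | CC(C)(O)CCCC1(C)CC(=O)c2cc(OCOC)c(Br)cc2O1
F2 | step 8 | (2R)-7-bromo-2-(4-hydroxy-4-methylpentyl)-6-(methoxymethoxy)-2-methylchroman-4-one | CC(C)(O)CCC[C@]1(C)CC(=O)c2cc(OCOC)c(Br)cc2O1
F3 | step 8 | (2S)-7-bromo-2-(4-hydroxy-4-methylpentyl)-6-(methoxymethoxy)-2-methylchroman-4-one | CC(C)(O)CCC[C@@]1(C)CC(=O)c2cc(OCOC)c(Br)cc2O1
F4 | step 4 | (2S)-6-methylhept-5-en-2-yl methanesulfonate | CC(C)=CCC[C@H](C)OS(C)(=O)=O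
F5 | step 5 | 1-[2-{[(2R)-5-(acetoxymercurio)-6-hydroxy-6-methylheptan-2-yl]oxy}-4-bromo-5-(methoxymethoxy)phenyl]ethan-1-one | CC(=O)O[Hg]C(CC[C@@H](C)Oc1cc(Br)c(OCOC)cc1C(C)=O)C(C)(C)O
F6 | step 5 | 1-[4-bromo-2-{[(2R)-6-hydroxy-6-methylheptan-2-yl]oxy}-5-(methoxymethoxy)phenyl]ethan-1-ol (epimers at the carbinol carbon) | CC(C)(O)CCC[C@@H](C)Oc1cc(Br)c(OCOC)cc1C(C)O
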